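**Retrosynthetic overview**
1. Cut the aryl–CH2 bond of the bridge. Ring B becomes an aryl iodide and ring A–CH2 becomes a β-boryl ketone, a boron homoenolate. The bridge carbon is normally the electrophilic formaldehyde (enone β) carbon but reacts here as the nucleophile, so a B-alkyl Suzuki–Miyaura coupling joins two normally electrophilic carbons.
2. The homoenolate comes from butyrylfilicinic acid and ICH2Bpin by C-alkylation at C-6, and it is used in the same flask.
3. Butyrylfilicinic acid comes from phloroglucinol by Friedel–Crafts butyrylation followed by dearomatising gem-dimethylation.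
4. The aryl iodide comes from 2,5-dimethylresorcinol by Friedel–Crafts butyrylation followed by iodination of the only free ring carbon.
5. No ring is built. Ring B is the purchased benzene ring. Ring A is the phloroglucinol ring, dearomatised in step 2 before the halves are joined in step 5.

Assumption: the target has no stereocentre (C-4 of ring A carries two identical methyl groups) and is achiral, so there is no enantiomer to select; all ring A compounds are drawn in the enol tautomer of the given SMILES.

**Step 1**
Reactants: 1 benzene-1,3,5-triol (phloroglucinol); 2 butanoyl chloride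
Product: 3 1-(2,4,6-trihydroxyphenyl)butan-1-one
Conditions: AlCl3 (3.5 equiv), CH2Cl2/PhNO2 1:1, 0 to 45 °C, 4 h; ice/1 M HCl
Reagents that add atoms: butanoyl chloride (2), CCCC(=O)Cl
Why: Friedel–Crafts acylation of a very electron-rich arene whose three free positions are equivalent, so only one isomer can form, and the AlCl3-chelated aryl ketone is deactivated towards a second acylation.

**Step 2**
Reactants: 3 1-(2,4,6-trihydroxyphenyl)butan-1-one; 4 iodomethane
Product: 5 2-butanoyl-3,5-dihydroxy-4,4-dimethylcyclohexa-2,5-dien-1-one (butyrylfilicinic acid)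
Conditions: NaOMe (3.0 equiv), MeI (2.2 equiv), MeOH, 0 °C to rt, 16 h; 1 M HCl
Reagents that add atoms: iodomethane (4), CI
Why: Dearomatising double C-alkylation of the phloroglucinol enolate, in which soft MeI attacks carbon, the first methyl makes that carbon the most nucleophilic site so the second enters geminally, and the new quaternary carbon carries two identical groups and is not a stereocentre.

**Step 3**
Reactants: 6 2,5-dimethylbenzene-1,3-diol (2,5-dimethylresorcinol); 2 butanoyl chloride
Product: 7 1-(2,4-dihydroxy-3,6-dimethylphenyl)butan-1-one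
Conditions: AlCl3 (2.5 equiv), CH2Cl2/PhNO2 1:1, 0 to 40 °C, 6 h; ice/1 M HCl
Reagents that add atoms: butanoyl chloride (2), CCCC(=O)Cl
Why: Friedel–Crafts acylation in which the two free positions of the mirror-symmetric diol are equivalent, each ortho to one OH and para to the other, so one regioisomer forms and the chelated ketone resists a second acylation.

**Step 4**
Reactants: 7 1-(2,4-dihydroxy-3,6-dimethylphenyl)butan-1-one; 8 N-iodosuccinimide
Product: 9 1-(2,4-dihydroxy-5-iodo-3,6-dimethylphenyl)butan-1-one
Conditions: NIS (1.05 equiv), MeCN, 0 °C to rt, dark, 2 h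
Reagents that add atoms: N-iodosuccinimide (8), O=C1CCC(=O)N1I
Why: Electrophilic aromatic iodination at the only unsubstituted ring carbon, which is ortho and para to the two hydroxyl groups and reacts far faster than the α-carbon of the hindered ketone.

**Step 5 (key step)**
Reactants: 5 butyrylfilicinic acid (1.1 equiv); 10 2-(iodomethyl)-4,4,5,5-tetramethyl-1,3,2-dioxaborolane (1.0 equiv); 9 1-(2,4-dihydroxy-5-iodo-3,6-dimethylphenyl)butan-1-one (0.9 equiv)
Product: 12 2-butanoyl-6-[(3-butanoyl-4,6-dihydroxy-2,5-dimethylphenyl)methyl]-3,5-dihydroxy-4,4-dimethylcyclohexa-2,5-dien-1-one (target), via boron homoenolate 11 (not isolated)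
Conditions: 5, 10, K2CO3 (2.5 equiv), DMF, 0 °C to rt, 4 h; then 9, PdCl2(dppf) (dppf = 1,1'-bis(diphenylphosphino)ferrocene, 5 mol %), K2CO3 (4 equiv), degassed H2O (DMF/H2O 8:1), 50 °C, 6 h; 1 M HCl
Reagents that add atoms: 2-(iodomethyl)-4,4,5,5-tetramethyl-1,3,2-dioxaborolane (10), ICB1OC(C)(C)C(C)(C)O1
Why: Proposed new method: soft C-6 of the dipotassium salt of 5 displaces iodide from 10 (the same C-alkylation that MeI shows at this carbon) to give the β-boryl ketone 11, a boron homoenolate in which the bridge carbon, normally the electrophilic formaldehyde or enone β-carbon, is nucleophilic, its enolate oxygen closes a five-membered O→B ate complex that primes transmetalation to the aryl–palladium iodide formed by oxidative addition of zerovalent palladium to 9, the neighbouring C-6 is sp2 so β-hydride elimination is impossible, and reductive elimination joins two carbons that are both normally electrophilic; the closest known reaction types are enolate alkylation with halomethylboronic esters and the B-alkyl Suzuki–Miyaura coupling of β-boryl carbonyl compounds with aryl halides, and no stereocentre is formed.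

**Compound list**
1 | benzene-1,3,5-triol (phloroglucinol) | Oc1cc(O)cc(O)c1 | starting material
2 | butanoyl chloride | CCCC(=O)Cl | starting material
3 | 1-(2,4,6-trihydroxyphenyl)butan-1-one | CCCC(=O)c1c(O)cc(O)cc1O | intermediate
4 | iodomethane | CI | starting material
5 | 2-butanoyl-3,5-dihydroxy-4,4-dimethylcyclohexa-2,5-dien-1-one (butyrylfilicinic acid) | CCCC(=O)C1=C(O)C(C)(C)C(O)=CC1=O | intermediate
6 | 2,5-dimethylbenzene-1,3-diol | Cc1cc(O)c(C)c(O)c1 | starting material
7 | 1-(2,4-dihydroxy-3,6-dimethylphenyl)butan-1-one | CCCC(=O)c1c(C)cc(O)c(C)c1O | intermediate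
8 | N-iodosuccinimide | O=C1CCC(=O)N1I | starting material
9 | 1-(2,4-dihydroxy-5-iodo-3,6-dimethylphenyl)butan-1-one | CCCC(=O)c1c(C)c(I)c(O)c(C)c1O | intermediate
10 | 2-(iodomethyl)-4,4,5,5-tetramethyl-1,3,2-dioxaborolane | ICB1OC(C)(C)C(C)(C)O1 | starting material
11 | 2-butanoyl-3,5-dihydroxy-4,4-dimethyl-6-[(4,4,5,5-tetramethyl-1,3,2-dioxaborolan-2-yl)methyl]cyclohexa-2,5-dien-1-one (boron homoenolate) | CCCC(=O)C1=C(O)C(C)(C)C(O)=C(CB2OC(C)(C)C(C)(C)O2)C1=O | intermediate
12 | 2-butanoyl-6-[(3-butanoyl-4,6-dihydroxy-2,5-dimethylphenyl)methyl]-3,5-dihydroxy-4,4-dimethylcyclohexa-2,5-dien-1-one | CCCC(=O)C1=C(O)C(C)(C)C(O)=C(Cc2c(C)c(C(=O)CCC)c(O)c(C)c2O)C1=O | target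

**Total steps:** 5. **Longest linear sequence:** 3 (steps 1, 2, 5 or steps 3, 4, 5).

**Steps most likely to fail**

**Step 5 (highest risk).**
- The alkylation may give some O- or double alkylation.
- The pinacol ester may transmetalate slowly.
- The bis-phenoxide of 9 is a poor partner for oxidative addition.
- Warm carbonate can scramble the bridge of 12 by retro-Michael cleavage (rottlerone-type change).

The fallback sets out from 11 and 9 and comes back at 12. It keeps the homoenolate polarity but becomes a stepwise, protected sequence. The first stage is stopped and crude 11 is stirred with aqueous KHF2 in MeOH. This gives crystalline potassium [(5-butanoyl-2,4-dihydroxy-3,3-dimethyl-6-oxocyclohexa-1,4-dien-1-yl)methyl]trifluoroborate F1, which is freed from O-alkylated material by recrystallisation. Compound 9 is treated with NaH and chloromethyl methyl ether in DMF to give 1-[5-iodo-2,4-bis(methoxymethoxy)-3,6-dimethylphenyl]butan-1-one F2. Its ethers speed oxidative addition and remove the phenoxides that drive scrambling. The two are coupled with Pd(OAc)2/RuPhos and K2CO3 in toluene/H2O at 85 °C to give 2-butanoyl-6-{[3-butanoyl-4,6-bis(methoxymethoxy)-2,5-dimethylphenyl]methyl}-3,5-dihydroxy-4,4-dimethylcyclohexa-2,5-dien-1-one F3. HCl in MeOH at rt then releases 12.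

**Step 2.** Two successive methylations give a statistical mixture of mono-, 3,5-di-, tri- and tetramethyl products. The fallback sets out from 2 and 4 and comes back at 5. Purchased 2-methylbenzene-1,3,5-triol is acylated with 2 and AlCl3 at either of its two equivalent free positions. This gives 1-(2,4,6-trihydroxy-3-methylphenyl)butan-1-one F4. Only one dearomatising methylation is then needed (4, 1.0 equiv, NaOMe, MeOH, 0 °C). It occurs at the methyl-bearing, most nucleophilic carbon and gives 5.

**Step 3.** The acyl group must enter between an OH and a methyl group, so O-acylation or incomplete conversion is possible. The fallback sets out from 6 and comes back at 7 by a Houben–Hoesch reaction. Compound 6, butanenitrile, ZnCl2 and dry HCl in Et2O at 0 °C precipitate 1-(2,4-dihydroxy-3,6-dimethylphenyl)butan-1-iminium chloride F5. This salt cannot react a second time, and boiling it in water gives 7.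

**Further compounds**
F1 | step 5 | potassium [(5-butanoyl-2,4-dihydroxy-3,3-dimethyl-6-oxocyclohexa-1,4-dien-1-yl)methyl]trifluoroborate | [K+].CCCC(=O)C1=C(O)C(C)(C)C(O)=C(C[B-](F)(F)F)C1=O
F2 | step 5 | 1-[5-iodo-2,4-bis(methoxymethoxy)-3,6-dimethylphenyl]butan-1-one | CCCC(=O)c1c(C)c(I)c(OCOC)c(C)c1OCOC
F3 | step 5 | 2-butanoyl-6-{[3-butanoyl-4,6-bis(methoxymethoxy)-2,5-dimethylphenyl]methyl}-3,5-dihydroxy-4,4-dimethylcyclohexa-2,5-dien-1-one | CCCC(=O)C1=C(O)C(C)(C)C(O)=C(Cc2c(C)c(C(=O)CCC)c(OCOC)c(C)c2OCOC)C1=O
F4 | step 2 | 1-(2,4,6-trihydroxy-3-methylphenyl)butan-1-one | CCCC(=O)c1c(O)cc(O)c(C)c1O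
F5 | step 3 | 1-(2,4-dihydroxy-3,6-dimethylphenyl)butan-1-iminium chloride | [Cl-].CCCC(=[NH2+])c1c(C)cc(O)c(C)c1O
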